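## Retrosynthetic overview

1. The only ring, the cyclohexene, is formed last by ring-closing metathesis across C2=C3 of an acyclic 1,7-diene that already carries all four stereocentres and the final ester pattern.
2. The C6–C1 bond of that diene comes from a syn-selective acetoxyallylation of an α-benzoyloxy aldehyde. The nucleophile is acrolein with its carbonyl carbon turned into a carbanion equivalent (an α-acetoxyallyl anion), so two carbonyl carbons are joined and C1–OAc / C6–OH arrive already differentiated.
3. The C4–C5 bond is made the same way, by benzoyloxyallylation of 2-(benzoyloxymethyl)acrolein. The new vinyl group is then converted to the aldehyde by cross-metathesis and ozonolysis.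
4. The enal comes from 2-methylidenepropane-1,3-diol. Both allyl donors come from acrolein and an acyl chloride.

Atom labels used throughout (target ring): C1 (OAc), C2=C3 (C3 carries C7H2OBz), C4 (OH), C5 (OBz), C6 (OH). The same labels are kept for the open-chain precursors.

Assumption: the (R,R)-salen chromium catalyst is taken to direct Re-face addition and the (S,S)-catalyst Si-face addition to the aldehyde; if a first run shows the opposite sense, the two ligand enantiomers are exchanged between steps 4 and 8. Here salen-H2 is N,N′-bis(3,5-di-tert-butylsalicylidene)cyclohexane-1,2-diamine.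

## Route

Step 1
Reactants: 1 2-methylidenepropane-1,3-diol; 2 benzoyl chloride
Product: 3 2-(hydroxymethyl)prop-2-en-1-yl benzoate
Conditions: 1 (3 equiv, excess recovered), BzCl (1 equiv), Et3N, DMAP (cat.), CH2Cl2, −20 °C
Reagents that add atoms: benzoyl chloride (2), O=C(Cl)c1ccccc1
Why: Statistical mono-esterification of a symmetrical primary 1,3-diol used in excess; no stereocentre is involved.

Step 2
Reactants: 3 2-(hydroxymethyl)prop-2-en-1-yl benzoate
Product: 4 2-formylprop-2-en-1-yl benzoate
Conditions: activated MnO2 (10 equiv), CH2Cl2, rt; used at once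
Reagents that add atoms: none
Why: Chemoselective allylic alcohol oxidation gives the α-substituted acrolein without touching the ester; no stereocentre is involved.

Step 3
Reactants: 5 acrolein; 2 benzoyl chloride
Product: 6 3-chloroprop-1-en-1-yl benzoate (E/Z mixture)
Conditions: ZnCl2 (2 mol %), CH2Cl2, −20 °C → rt; distil
Reagents that add atoms: benzoyl chloride (2), O=C(Cl)c1ccccc1
Why: Lewis-acid-catalysed 1,4-addition of the acyl chloride across the enal converts the electrophilic carbonyl carbon of acrolein into the latent nucleophilic terminus of an allyl chloride; the alkene geometry is lost in the allyl metal, so the E/Z mixture is used as such.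

Step 4
Reactants: 4 2-formylprop-2-en-1-yl benzoate; 6 3-chloroprop-1-en-1-yl benzoate
Product: 7 (3S,4S)-2-methylidene-3-[(triethylsilyl)oxy]hex-5-ene-1,4-diyl dibenzoate
Conditions: CrCl3 (10 mol %), Mn powder (3 equiv), (R,R)-salen-H2 (12 mol %), Et3N (25 mol %), 6 (1.5 equiv), Et3SiCl (1.5 equiv), MeCN, rt, slow addition of 4; NaHCO3 work-up
Reagents that add atoms: 3-chloroprop-1-en-1-yl benzoate (6), ClCC=COC(=O)c1ccccc1; chlorotriethylsilane, CC[Si](CC)(CC)Cl
Why: Catalytic asymmetric Nozaki–Hiyama–Kishi-type acyloxyallylation in which the allylchromium from 6 attacks through its oxygen-bearing carbon (acrolein of reversed polarity); the salen chromium species reacts through an open transition state that gives the syn adduct, the (R,R)-ligand directs Re-face attack to set C4 (S) and C5 (S), and the chromium alkoxide is released as the triethylsilyl ether, the only protecting group of the route.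

Step 5
Reactants: 7 (3S,4S)-2-methylidene-3-[(triethylsilyl)oxy]hex-5-ene-1,4-diyl dibenzoate; 8 2-methylbut-2-ene
Product: 9 (3S,4S)-6-methyl-2-methylidene-3-[(triethylsilyl)oxy]hept-5-ene-1,4-diyl dibenzoate
Conditions: 8 (co-solvent, about 50 equiv), second-generation Hoveyda–Grubbs catalyst (5 mol %), CH2Cl2, 40 °C, sealed
Reagents that add atoms: 2-methylbut-2-ene (8), CC=C(C)C
Why: Olefin cross-metathesis in which only the monosubstituted vinyl group is a competent partner (the hindered 1,1-disubstituted alkene is inert), turning it into an electron-rich trisubstituted alkene that can be cleaved selectively; no stereocentre is touched.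

Step 6
Reactants: 9 (3S,4S)-6-methyl-2-methylidene-3-[(triethylsilyl)oxy]hept-5-ene-1,4-diyl dibenzoate
Product: 11 (2R,3S)-4-methylidene-1-oxo-3-[(triethylsilyl)oxy]pentane-2,5-diyl dibenzoate, via secondary ozonide 10 (not isolated)
Conditions: O3 (1.0 equiv, Sudan Red 7B end-point), CH2Cl2, −78 °C; Me2S, −78 °C → rt; crude aldehyde used directly
Reagents that add atoms: ozone, [O-][O+]=O
Why: Criegee ozonolysis in which the trisubstituted alkene reacts much faster than the 1,1-disubstituted alkene, which carries two allylic oxygens and sits beside the bulky silyl ether; C4 and C5 are untouched, and the α-benzoyloxy aldehyde is not chromatographed so as to avoid epimerisation.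

Step 7
Reactants: 5 acrolein; 12 acetyl chloride
Product: 13 3-chloroprop-1-en-1-yl acetate (E/Z mixture)
Conditions: ZnCl2 (2 mol %), CH2Cl2, −20 °C → rt; distil
Reagents that add atoms: acetyl chloride (12), CC(Cl)=O
Why: Same Lewis-acid-catalysed 1,4-addition of an acyl chloride to acrolein as in step 3, giving the acetate analogue of the reversed-polarity enal reagent.

Step 8 (key step)
Reactants: 11 (2R,3S)-4-methylidene-1-oxo-3-[(triethylsilyl)oxy]pentane-2,5-diyl dibenzoate; 13 3-chloroprop-1-en-1-yl acetate
Product: 15 (3S,4R,5S,6R)-6-(acetyloxy)-2-[(benzoyloxy)methyl]-3,5-dihydroxyocta-1,7-dien-4-yl benzoate, via bis-silyl ether 14 (not isolated)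
Conditions: CrCl3 (10 mol %), Mn powder (3 equiv), (S,S)-salen-H2 (12 mol %), Et3N (25 mol %), 13 (1.5 equiv), Me3SiCl (1.5 equiv), MeCN, rt; then 1 M aq. HCl, THF, 0 °C → rt
Reagents that add atoms: 3-chloroprop-1-en-1-yl acetate (13), CC(=O)OC=CCCl; chlorotrimethylsilane, C[Si](C)(C)Cl (silicon kept only in 14)
Why: Second chromium-catalysed asymmetric Nozaki–Hiyama–Kishi-type acyloxyallylation, joining the aldehyde carbon C6 to the former carbonyl carbon of acrolein (C1, now the nucleophile); the syn-selective open transition state sets C6–OH/C1–OAc threo, and Si-face attack is favoured both by the (S,S)-ligand and by the substrate (polar Felkin–Anh anti to C5–OBz, reinforced by 1,3-anti induction from C4–OSiEt3), giving C6 (S) and C1 (R) with the acetate and free hydroxyl already in their final places; the minor enantiomer carried from step 4 ends up as a separable diastereomer.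

Step 9
Reactants: 15 (3S,4R,5S,6R)-6-(acetyloxy)-2-[(benzoyloxy)methyl]-3,5-dihydroxyocta-1,7-dien-4-yl benzoate
Product: 16 (1R,2S,5R,6S)-5-(acetyloxy)-3-[(benzoyloxy)methyl]-2,6-dihydroxycyclohex-3-en-1-yl benzoate (target, CNP0169028.1)
Conditions: second-generation Hoveyda–Grubbs catalyst (10 mol %), 2,6-dichloro-1,4-benzoquinone (20 mol %), toluene (5 mM), 60 °C
Reagents that add atoms: none
Why: Ring-closing metathesis of the vinyl group with the 1,1-disubstituted alkene (helped by the free allylic hydroxyl) closes the six-membered ring as the trisubstituted C2=C3 alkene; no stereocentre is touched, and the neutral conditions avoid acyl migration.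

## Compound list

1 | 2-methylidenepropane-1,3-diol | C=C(CO)CO | starting material
2 | benzoyl chloride | O=C(Cl)c1ccccc1 | starting material
3 | 2-(hydroxymethyl)prop-2-en-1-yl benzoate | C=C(CO)COC(=O)c1ccccc1 | intermediate
4 | 2-formylprop-2-en-1-yl benzoate | C=C(C=O)COC(=O)c1ccccc1 | intermediate
5 | acrolein (prop-2-enal) | C=CC=O | starting material
6 | 3-chloroprop-1-en-1-yl benzoate (E/Z mixture) | ClCC=COC(=O)c1ccccc1 | intermediate
7 | (3S,4S)-2-methylidene-3-[(triethylsilyl)oxy]hex-5-ene-1,4-diyl dibenzoate | C=C[C@H](OC(=O)c1ccccc1)[C@@H](O[Si](CC)(CC)CC)C(=C)COC(=O)c1ccccc1 | intermediate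
8 | 2-methylbut-2-ene | CC=C(C)C | starting material
9 | (3S,4S)-6-methyl-2-methylidene-3-[(triethylsilyl)oxy]hept-5-ene-1,4-diyl dibenzoate | CC(C)=C[C@H](OC(=O)c1ccccc1)[C@@H](O[Si](CC)(CC)CC)C(=C)COC(=O)c1ccccc1 | intermediate
10 | (1R,2S)-1-(5,5-dimethyl-1,2,4-trioxolan-3-yl)-3-methylidene-2-[(triethylsilyl)oxy]butane-1,4-diyl dibenzoate (secondary ozonide, both epimers at the trioxolane carbon) | CC1(C)OOC(O1)[C@H](OC(=O)c1ccccc1)[C@@H](O[Si](CC)(CC)CC)C(=C)COC(=O)c1ccccc1 | intermediate
11 | (2R,3S)-4-methylidene-1-oxo-3-[(triethylsilyl)oxy]pentane-2,5-diyl dibenzoate | O=C[C@H](OC(=O)c1ccccc1)[C@@H](O[Si](CC)(CC)CC)C(=C)COC(=O)c1ccccc1 | intermediate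
12 | acetyl chloride | CC(Cl)=O | starting material
13 | 3-chloroprop-1-en-1-yl acetate (E/Z mixture) | CC(=O)OC=CCCl | intermediate
14 | (3S,4R,5S,6R)-6-(acetyloxy)-2-[(benzoyloxy)methyl]-3-[(triethylsilyl)oxy]-5-[(trimethylsilyl)oxy]octa-1,7-dien-4-yl benzoate | C=C[C@@H](OC(C)=O)[C@H](O[Si](C)(C)C)[C@H](OC(=O)c1ccccc1)[C@@H](O[Si](CC)(CC)CC)C(=C)COC(=O)c1ccccc1 | intermediate
15 | (3S,4R,5S,6R)-6-(acetyloxy)-2-[(benzoyloxy)methyl]-3,5-dihydroxyocta-1,7-dien-4-yl benzoate | C=C[C@@H](OC(C)=O)[C@H](O)[C@H](OC(=O)c1ccccc1)[C@@H](O)C(=C)COC(=O)c1ccccc1 | intermediate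
16 | (1R,2S,5R,6S)-5-(acetyloxy)-3-[(benzoyloxy)methyl]-2,6-dihydroxycyclohex-3-en-1-yl benzoate | CC(=O)O[C@@H]1C=C(COC(=O)c2ccccc2)[C@H](O)[C@@H](OC(=O)c2ccccc2)[C@H]1O | target

## Step count and risks

Total steps: 9 (including the two one-step reagent preparations, steps 3 and 7). Longest linear sequence: 7 steps (1, 2, 4, 5, 6, 8, 9).

The three steps most likely to fail:

Step 8 is the riskiest. It needs syn selectivity and the correct face on a labile α-benzoyloxy aldehyde, and the acetate reagent has less precedent under chromium–salen catalysis than bulkier esters. The fallback sets out from 11 and comes back at 15, swapping catalyst control for a substrate-controlled alkoxyallyl stannane and installing the acetate afterwards. Aldehyde 11 is treated with (Z)-tributyl[3-(methoxymethoxy)prop-2-en-1-yl]stannane and BF3·OEt2 in CH2Cl2 at −78 °C (open antiperiplanar transition state, syn diol unit, Felkin–Anh face) to give the methoxymethyl ether adduct F1. The free C6 hydroxyl is capped with Et3SiOTf and 2,6-lutidine to give the bis(triethylsilyl) ether F2. Me2BBr at −78 °C removes the methoxymethyl group to give the allylic alcohol F3, and Ac2O with pyridine and DMAP gives the acetate F4. 1 M aq. HCl in THF then removes both silyl groups to give 15.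

Step 4 is the second risk. Enantio- and syn-selectivity have to be achieved with the benzoate reagent on a reactive 2-substituted acrolein that can also undergo reductive dimerisation. The fallback sets out from 4 and comes back at 7, using a stoichiometric chiral boron reagent. Enal 4 is added at −78 °C to (Z)-[3-(methoxymethoxy)allyl]diisopinocampheylborane, made from allyl methoxymethyl ether, sec-BuLi, the B-methoxydiisopinocampheylborane enantiomer that attacks the Re face, and BF3·OEt2. Ethanolamine work-up gives the syn methoxymethyl ether alcohol F5. Et3SiCl and imidazole give the silyl ether F6, Me2BBr at −78 °C gives the allylic alcohol F7, and BzCl with pyridine gives 7.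

Step 6 is the third risk. One of two alkenes must be cleaved cleanly, and the product is an epimerisable α-benzoyloxy aldehyde. The fallback sets out from 9 and comes back at 11, replacing ozone by a two-stage glycol cleavage. Dihydroxylation of the trisubstituted alkene with K2OsO4·2H2O (2 mol %) and N-methylmorpholine N-oxide in acetone/water gives the diol F8 (both epimers at the new secondary carbinol). NaIO4 in buffered THF/water then cleaves it to 11.

## Further compounds

F1 | step 8 | (3S,4S,5S,6R)-2-[(benzoyloxy)methyl]-5-hydroxy-6-(methoxymethoxy)-3-[(triethylsilyl)oxy]octa-1,7-dien-4-yl benzoate | C=C[C@@H](OCOC)[C@H](O)[C@H](OC(=O)c1ccccc1)[C@@H](O[Si](CC)(CC)CC)C(=C)COC(=O)c1ccccc1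
F2 | step 8 | (3S,4R,5S,6R)-2-[(benzoyloxy)methyl]-6-(methoxymethoxy)-3,5-bis[(triethylsilyl)oxy]octa-1,7-dien-4-yl benzoate | C=C[C@@H](OCOC)[C@H](O[Si](CC)(CC)CC)[C@H](OC(=O)c1ccccc1)[C@@H](O[Si](CC)(CC)CC)C(=C)COC(=O)c1ccccc1
F3 | step 8 | (3S,4R,5S,6R)-2-[(benzoyloxy)methyl]-6-hydroxy-3,5-bis[(triethylsilyl)oxy]octa-1,7-dien-4-yl benzoate | C=C[C@@H](O)[C@H](O[Si](CC)(CC)CC)[C@H](OC(=O)c1ccccc1)[C@@H](O[Si](CC)(CC)CC)C(=C)COC(=O)c1ccccc1
F4 | step 8 | (3S,4R,5S,6R)-6-(acetyloxy)-2-[(benzoyloxy)methyl]-3,5-bis[(triethylsilyl)oxy]octa-1,7-dien-4-yl benzoate | C=C[C@@H](OC(C)=O)[C@H](O[Si](CC)(CC)CC)[C@H](OC(=O)c1ccccc1)[C@@H](O[Si](CC)(CC)CC)C(=C)COC(=O)c1ccccc1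
F5 | step 4 | (3S,4S)-3-hydroxy-4-(methoxymethoxy)-2-methylidenehex-5-en-1-yl benzoate | C=C[C@H](OCOC)[C@@H](O)C(=C)COC(=O)c1ccccc1
F6 | step 4 | (3S,4S)-4-(methoxymethoxy)-2-methylidene-3-[(triethylsilyl)oxy]hex-5-en-1-yl benzoate | C=C[C@H](OCOC)[C@@H](O[Si](CC)(CC)CC)C(=C)COC(=O)c1ccccc1
F7 | step 4 | (3S,4S)-4-hydroxy-2-methylidene-3-[(triethylsilyl)oxy]hex-5-en-1-yl benzoate | C=C[C@H](O)[C@@H](O[Si](CC)(CC)CC)C(=C)COC(=O)c1ccccc1
F8 | step 6 | (3S,4S)-5,6-dihydroxy-6-methyl-2-methylidene-3-[(triethylsilyl)oxy]heptane-1,4-diyl dibenzoate (both C5 epimers) | CC(C)(O)C(O)[C@H](OC(=O)c1ccccc1)[C@@H](O[Si](CC)(CC)CC)C(=C)COC(=O)c1ccccc1
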